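**Plan**

1. Cuts, in retrosynthetic order: the bond from the veratryl ring to the carbinol carbon C7 (gives aryl Grignard 13 and aldehyde 19, C7 at the aldehyde oxidation level); the C8–O aryl ether bond (gives phenol 16 and ethyl (S)-lactate 17); the oxolane C5–veratryl bond (gives sulfone 12 and arylzinc 14); the C4–CH3 bond; the C2–C3 bond (crotylboration of O-benzylvanillin 1).
2. Forward: (Z)-crotylboration, hydroboration and oxidative lactonisation close the five-membered lactone that becomes the oxolane ring. α-Methylation, reduction, sulfone formation and arylation complete the 2,5-diaryl-3,4-dimethyloxolane. Debenzylation, Mitsunobu etherification, ester-to-aldehyde reduction and aryl addition then build the side chain.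
3. Stereochemistry: oxolane C2 and C3 come from catalyst-controlled syn-crotylboration; C4 from trans-alkylation of the lactone enolate; C5 from addition to the oxocarbenium ion on the face away from the C2 aryl/C3 methyl pair; C8 from (S)-lactate with Mitsunobu inversion; C7 from 1,2-chelation control in the last step.
4. Enabling feature: C8 carries the oxygen of a guaiacyl (2-methoxyphenyl) ether. That ether oxygen, the ortho-methoxy oxygen on the same benzene ring and the C7 aldehyde oxygen can hold one magnesium ion in two fused five-membered chelate rings, so that only the C8 methyl/hydrogen pair differentiates the two faces of C7=O.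

Key step: step 11

Remark: compounds 1, 2, 13 and 17 and the phosphoric acid catalyst are taken as commercial. Boron, aluminium and magnesium alkoxides that are only hydrolysed on aqueous work-up are not counted as separate compounds. Lactols 7 and 11 and sulfone 12 are epimer mixtures at the anomeric carbon, which converge in the following step.

**Step 1**
Reactants: 1 4-(benzyloxy)-3-methoxybenzaldehyde; 2 (Z)-crotylboronic acid pinacol ester
Product: 3 (1S,2R)-1-[4-(benzyloxy)-3-methoxyphenyl]-2-methylbut-3-en-1-ol
Conditions: (S)-TRIP phosphoric acid (5 mol %), 4 Å MS, PhMe, −30 °C; aq. NaHCO3 work-up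
Reagents that add atoms: none
Why: Chiral-phosphoric-acid-catalysed aldehyde crotylboration through a closed six-membered chair transition state, in which the (Z)-crotyl geometry sets the syn relation of hydroxyl and methyl and the (S)-configured catalyst, bound to the boronate oxygen and the formyl hydrogen, should direct attack to the si face of the aldehyde to give the (1S,2R) alcohol.

**Step 2**
Reactants: 3 (1S,2R)-1-[4-(benzyloxy)-3-methoxyphenyl]-2-methylbut-3-en-1-ol
Product: 5 (1S,2R)-1-[4-(benzyloxy)-3-methoxyphenyl]-2-methylbutane-1,4-diol, via B-alkyl-9-borabicyclononane 4 (not isolated)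
Conditions: 9-BBN, THF, 0 °C to rt; then NaOH, H2O2, 0 °C to rt
Reagents that add atoms: hydrogen peroxide, OO
Why: Anti-Markovnikov hydroboration of the terminal alkene with the bulky 9-BBN places boron on the terminal carbon, and alkaline peroxide oxidation replaces boron by hydroxyl without touching the two existing stereocentres.

**Step 3**
Reactants: 5 (1S,2R)-1-[4-(benzyloxy)-3-methoxyphenyl]-2-methylbutane-1,4-diol
Product: 8 (4R,5S)-5-[4-(benzyloxy)-3-methoxyphenyl]-4-methyloxolan-2-one, via hydroxy aldehyde 6 (not isolated), via lactol 7 (not isolated)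
Conditions: TEMPO (cat.), PhI(OAc)2, CH2Cl2, rt
Reagents that add atoms: none
Why: Oxoammonium (TEMPO/PhI(OAc)2) oxidation takes the primary alcohol selectively to the aldehyde, which closes with the benzylic hydroxyl to the five-membered lactol and is oxidised on to the γ-lactone, the stereocentres not being involved.

**Step 4**
Reactants: 8 (4R,5S)-5-[4-(benzyloxy)-3-methoxyphenyl]-4-methyloxolan-2-one
Product: 10 (3R,4R,5S)-5-[4-(benzyloxy)-3-methoxyphenyl]-3,4-dimethyloxolan-2-one, via lithium enolate 9 (not isolated)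
Conditions: LiN(SiMe3)2, THF, −78 °C; then MeI, −78 to −40 °C
Reagents that add atoms: iodomethane, CI
Why: Alkylation of the lithium lactone enolate should occur on the ring face opposite the cis-related β-methyl and γ-aryl groups, so the new methyl group is set trans to the β-methyl group (3R).

**Step 5**
Reactants: 10 (3R,4R,5S)-5-[4-(benzyloxy)-3-methoxyphenyl]-3,4-dimethyloxolan-2-one
Product: 11 (3R,4R,5S)-5-[4-(benzyloxy)-3-methoxyphenyl]-3,4-dimethyloxolan-2-ol (mixture of C2 epimers)
Conditions: i-Bu2AlH, CH2Cl2, −78 °C; aq. potassium sodium tartrate work-up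
Reagents that add atoms: none
Why: Partial reduction of a γ-lactone with i-Bu2AlH at low temperature stops at the tetrahedral aluminium lactolate, which releases the lactol on work-up.

**Step 6**
Reactants: 11 (3R,4R,5S)-5-[4-(benzyloxy)-3-methoxyphenyl]-3,4-dimethyloxolan-2-ol
Product: 12 (3R,4R,5S)-2-(benzenesulfonyl)-5-[4-(benzyloxy)-3-methoxyphenyl]-3,4-dimethyloxolane (mixture of C2 epimers)
Conditions: PhSO2H, CaCl2, CH2Cl2, rt
Reagents that add atoms: benzenesulfinic acid, O=S(O)c1ccccc1
Why: Anomeric substitution of a lactol by sulfinic acid: the mildly acidic reagent ionises the lactol to the cyclic oxocarbenium ion, which is trapped at sulfur to give the 2-sulfonyl cyclic ether while CaCl2 takes up the water.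

**Step 7**
Reactants: 12 (3R,4R,5S)-2-(benzenesulfonyl)-5-[4-(benzyloxy)-3-methoxyphenyl]-3,4-dimethyloxolane; 13 (3,4-dimethoxyphenyl)magnesium bromide
Product: 15 (2S,3R,4R,5S)-2-[4-(benzyloxy)-3-methoxyphenyl]-5-(3,4-dimethoxyphenyl)-3,4-dimethyloxolane, via arylzinc bromide 14 (not isolated)
Conditions: 13, ZnBr2, THF, rt, 30 min; then 12, THF, rt
Reagents that add atoms: none
Why: Addition of an organozinc reagent to a 2-sulfonyl cyclic ether: zinc bromide ionises the sulfone to the five-membered oxocarbenium ion, and the arylzinc should add by inside attack on the face away from the cis-related aryl and methyl groups at the far side of the ring, which sets the new aryl group cis to its neighbouring methyl group and trans to the other aryl group.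

**Step 8**
Reactants: 15 (2S,3R,4R,5S)-2-[4-(benzyloxy)-3-methoxyphenyl]-5-(3,4-dimethoxyphenyl)-3,4-dimethyloxolane
Product: 16 4-[(2S,3R,4R,5S)-5-(3,4-dimethoxyphenyl)-3,4-dimethyloxolan-2-yl]-2-methoxyphenol
Conditions: H2 (1 atm), Pd/C, EtOAc, rt
Reagents that add atoms: none
Why: Hydrogenolysis of the benzyl aryl ether over Pd/C should be much faster than cleavage of the cyclic dibenzylic ether, so the phenol is released with the oxolane ring intact.

**Step 9**
Reactants: 16 4-[(2S,3R,4R,5S)-5-(3,4-dimethoxyphenyl)-3,4-dimethyloxolan-2-yl]-2-methoxyphenol; 17 ethyl (2S)-2-hydroxypropanoate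
Product: 18 ethyl (2R)-2-{4-[(2S,3R,4R,5S)-5-(3,4-dimethoxyphenyl)-3,4-dimethyloxolan-2-yl]-2-methoxyphenoxy}propanoate
Conditions: PPh3, DIAD, THF, 0 °C to rt
Reagents that add atoms: none
Why: Mitsunobu etherification of the phenol with the secondary alcohol of ethyl (S)-lactate proceeds by SN2 displacement of the oxyphosphonium group with inversion, which sets C8 as R.

**Step 10**
Reactants: 18 ethyl (2R)-2-{4-[(2S,3R,4R,5S)-5-(3,4-dimethoxyphenyl)-3,4-dimethyloxolan-2-yl]-2-methoxyphenoxy}propanoate
Product: 19 (2R)-2-{4-[(2S,3R,4R,5S)-5-(3,4-dimethoxyphenyl)-3,4-dimethyloxolan-2-yl]-2-methoxyphenoxy}propanal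
Conditions: i-Bu2AlH, CH2Cl2, −78 °C; MeOH, then cold aq. potassium sodium tartrate; crude product used at once
Reagents that add atoms: none
Why: At −78 °C an α-aryloxy ester is reduced by i-Bu2AlH only as far as the chelate-stabilised hemiacetal aluminate, which releases the aldehyde on cold work-up, and immediate use of the crude aldehyde should keep the α-stereocentre from epimerising.

**Step 11**
Reactants: 19 (2R)-2-{4-[(2S,3R,4R,5S)-5-(3,4-dimethoxyphenyl)-3,4-dimethyloxolan-2-yl]-2-methoxyphenoxy}propanal; 13 (3,4-dimethoxyphenyl)magnesium bromide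
Product: 20 (1R,2R)-1-(3,4-dimethoxyphenyl)-2-{4-[(2S,3R,4R,5S)-5-(3,4-dimethoxyphenyl)-3,4-dimethyloxolan-2-yl]-2-methoxyphenoxy}propan-1-ol
Conditions: MgBr2·OEt2, CH2Cl2, −78 °C, 30 min; then 13 (THF solution), −78 °C; aq. NH4Cl
Reagents that add atoms: none
Why: Cram-chelate addition of an aryl Grignard reagent to an α-aryloxy aldehyde: after MgBr2 pre-complexation in a weakly donating solvent one magnesium ion is held by the C7 aldehyde oxygen, the C8 ether oxygen and the ortho-methoxy oxygen of the guaiacyl ring, which locks C7=O and C8–O syn-periplanar in a five-membered chelate. The aryl group is transferred to the carbonyl face that carries the C8 hydrogen, anti to the C8 methyl group, so the aryl–C7 bond is formed and C7 is set as R (threo to C8) by 1,2-induction from the lactate-derived centre. The closest known reaction type is the chelation-controlled addition of Grignard reagents to 2-alkoxy- and 2-aryloxypropanals. No ring is closed in this step. The step needs diastereofacial selectivity for chelate over Felkin–Anh addition (which would give the 7S erythro epimer) and addition in preference to α-deprotonation; the first is secured by the two adjacent oxygen donors of the guaiacyl ether and the low-donor medium, the second by the low temperature and the high carbonyl reactivity of the aldehyde. The four oxolane stereocentres are remote from the reacting carbonyl and are not affected.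

**Compound list**

1 | 4-(benzyloxy)-3-methoxybenzaldehyde | COc1cc(C=O)ccc1OCc1ccccc1 | starting material
2 | 2-[(2Z)-but-2-en-1-yl]-4,4,5,5-tetramethyl-1,3,2-dioxaborolane ((Z)-crotylboronic acid pinacol ester) | C/C=C\CB1OC(C)(C)C(C)(C)O1 | starting material
3 | (1S,2R)-1-[4-(benzyloxy)-3-methoxyphenyl]-2-methylbut-3-en-1-ol | COc1cc([C@@H](O)[C@H](C)C=C)ccc1OCc1ccccc1 | intermediate
4 | 9-{(3R,4S)-4-[4-(benzyloxy)-3-methoxyphenyl]-4-hydroxy-3-methylbutyl}-9-borabicyclo[3.3.1]nonane | COc1cc([C@@H](O)[C@H](C)CCB2C3CCCC2CCC3)ccc1OCc1ccccc1 | intermediate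
5 | (1S,2R)-1-[4-(benzyloxy)-3-methoxyphenyl]-2-methylbutane-1,4-diol | COc1cc([C@@H](O)[C@H](C)CCO)ccc1OCc1ccccc1 | intermediate
6 | (3R,4S)-4-[4-(benzyloxy)-3-methoxyphenyl]-4-hydroxy-3-methylbutanal | COc1cc([C@@H](O)[C@H](C)CC=O)ccc1OCc1ccccc1 | intermediate
7 | (4R,5S)-5-[4-(benzyloxy)-3-methoxyphenyl]-4-methyloxolan-2-ol (mixture of C2 epimers) | COc1cc([C@H]2OC(O)C[C@H]2C)ccc1OCc1ccccc1 | intermediate
8 | (4R,5S)-5-[4-(benzyloxy)-3-methoxyphenyl]-4-methyloxolan-2-one | COc1cc([C@H]2OC(=O)C[C@H]2C)ccc1OCc1ccccc1 | intermediate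
9 | lithium (4R,5S)-5-[4-(benzyloxy)-3-methoxyphenyl]-4-methyl-4,5-dihydrofuran-2-olate | COc1cc([C@H]2OC([O-])=C[C@H]2C)ccc1OCc1ccccc1.[Li+] | intermediate
10 | (3R,4R,5S)-5-[4-(benzyloxy)-3-methoxyphenyl]-3,4-dimethyloxolan-2-one | COc1cc([C@H]2OC(=O)[C@H](C)[C@H]2C)ccc1OCc1ccccc1 | intermediate
11 | (3R,4R,5S)-5-[4-(benzyloxy)-3-methoxyphenyl]-3,4-dimethyloxolan-2-ol (mixture of C2 epimers) | COc1cc([C@H]2OC(O)[C@H](C)[C@H]2C)ccc1OCc1ccccc1 | intermediate
12 | (3R,4R,5S)-2-(benzenesulfonyl)-5-[4-(benzyloxy)-3-methoxyphenyl]-3,4-dimethyloxolane (mixture of C2 epimers) | COc1cc([C@H]2OC(S(=O)(=O)c3ccccc3)[C@H](C)[C@H]2C)ccc1OCc1ccccc1 | intermediate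
13 | (3,4-dimethoxyphenyl)magnesium bromide | COc1ccc([Mg]Br)cc1OC | starting material
14 | (3,4-dimethoxyphenyl)zinc bromide | COc1ccc([Zn]Br)cc1OC | intermediate
15 | (2S,3R,4R,5S)-2-[4-(benzyloxy)-3-methoxyphenyl]-5-(3,4-dimethoxyphenyl)-3,4-dimethyloxolane | COc1cc([C@H]2O[C@H](c3ccc(OC)c(OC)c3)[C@H](C)[C@H]2C)ccc1OCc1ccccc1 | intermediate
16 | 4-[(2S,3R,4R,5S)-5-(3,4-dimethoxyphenyl)-3,4-dimethyloxolan-2-yl]-2-methoxyphenol | COc1cc([C@H]2O[C@H](c3ccc(OC)c(OC)c3)[C@H](C)[C@H]2C)ccc1O | intermediate
17 | ethyl (2S)-2-hydroxypropanoate (ethyl (S)-lactate) | C[C@H](O)C(=O)OCC | starting material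
18 | ethyl (2R)-2-{4-[(2S,3R,4R,5S)-5-(3,4-dimethoxyphenyl)-3,4-dimethyloxolan-2-yl]-2-methoxyphenoxy}propanoate | CCOC(=O)[C@@H](C)Oc1ccc([C@H]2O[C@H](c3ccc(OC)c(OC)c3)[C@H](C)[C@H]2C)cc1OC | intermediate
19 | (2R)-2-{4-[(2S,3R,4R,5S)-5-(3,4-dimethoxyphenyl)-3,4-dimethyloxolan-2-yl]-2-methoxyphenoxy}propanal | O=C[C@@H](C)Oc1ccc([C@H]2O[C@H](c3ccc(OC)c(OC)c3)[C@H](C)[C@H]2C)cc1OC | intermediate
20 | (1R,2R)-1-(3,4-dimethoxyphenyl)-2-{4-[(2S,3R,4R,5S)-5-(3,4-dimethoxyphenyl)-3,4-dimethyloxolan-2-yl]-2-methoxyphenoxy}propan-1-ol | COc1ccc([C@@H](O)[C@@H](C)Oc2ccc([C@H]3O[C@H](c4ccc(OC)c(OC)c4)[C@H](C)[C@H]3C)cc2OC)cc1OC | target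

**Step count and risks**

Total step count: 11. Longest linear sequence: 11 steps, from 1 to 20.

Steps most likely to fail:

Step 11. The aryl ether oxygen is a weak donor and the THF that comes with the Grignard reagent competes for magnesium, so addition through the non-chelated aldehyde (Felkin–Anh) may erode the facial selectivity, and α-deprotonation may erode C8. The fallback sets out from ester 18 and forms the same aryl–C7 bond at the ketone level, then sets C7 in a separate reduction. Aminolysis with MeNH(OMe)·HCl and i-PrMgCl in THF at −20 °C should give the N-methoxy-N-methylamide F1. Single addition of 13 in THF at 0 °C should give the aryl ketone F2. Reduction with LiBH(s-Bu)3 in THF at −78 °C, a bulky non-chelating hydride that should follow the Felkin–Anh model with the C8 aryloxy group anti to the incoming hydride, should give the threo alcohol and comes back to the route at 20.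

Step 10. Over-reduction to the primary alcohol and epimerisation of the α-aryloxy aldehyde during work-up are the concerns. The fallback sets out from 18. Full reduction with LiBH4 in THF at 0 °C should give the primary alcohol F3, which is configurationally stable and can be purified and stored. Parikh–Doering oxidation (SO3·pyridine, DMSO, i-Pr2NEt, CH2Cl2, 0 °C) immediately before the key step comes back to the route at 19.

Step 7. Slow ionisation of the sulfone, loss of a proton from the oxocarbenium ion to the 2,3-dihydrofuran, or slow aryl transfer from zinc may lower the conversion.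

**Further compounds**

F1 | step 11 | (2R)-2-{4-[(2S,3R,4R,5S)-5-(3,4-dimethoxyphenyl)-3,4-dimethyloxolan-2-yl]-2-methoxyphenoxy}-N-methoxy-N-methylpropanamide | CON(C)C(=O)[C@@H](C)Oc1ccc([C@H]2O[C@H](c3ccc(OC)c(OC)c3)[C@H](C)[C@H]2C)cc1OC
F2 | step 11 | (2R)-1-(3,4-dimethoxyphenyl)-2-{4-[(2S,3R,4R,5S)-5-(3,4-dimethoxyphenyl)-3,4-dimethyloxolan-2-yl]-2-methoxyphenoxy}propan-1-one | COc1ccc(C(=O)[C@@H](C)Oc2ccc([C@H]3O[C@H](c4ccc(OC)c(OC)c4)[C@H](C)[C@H]3C)cc2OC)cc1OC
F3 | step 10 | (2R)-2-{4-[(2S,3R,4R,5S)-5-(3,4-dimethoxyphenyl)-3,4-dimethyloxolan-2-yl]-2-methoxyphenoxy}propan-1-ol | OC[C@@H](C)Oc1ccc([C@H]2O[C@H](c3ccc(OC)c(OC)c3)[C@H](C)[C@H]2C)cc1OC
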